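**Plan**
Ring numbering: C1 is the carbonyl carbon, C2 the vinylic CH, C3 the carbon bearing the nonadecyl chain, and C4–C6 the three ring CH2 groups. The retrosynthesis cuts C1–C2 and C1–C6, so C1 leaves as carbon monoxide, and it re-joins C4 to C6 as a cyclopropane. The precursor is (henicos-1-en-2-yl)cyclopropane.
Enabling feature: C1 sits between the unsubstituted vinylic C2 and a saturated, unsubstituted C4–C5–C6 bridge that ends on alkene carbon C3. The ring without C1 is therefore a pent-2-ene-1,5-diyl unit, which is the ring-opened form of a 1-substituted vinylcyclopropane.
The three-membered ring (C4, C5, C6) is a temporary ring. Its strain pays for the event and it is consumed in the event, so no removal step follows.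
Further cuts are C2=C3 (Wittig methylenation) and C3–C4 (Weinreb ketone synthesis). These lead back to icosanoic acid, which supplies C3 and the whole chain, and to cyclopropylmagnesium bromide.
Forward order: the chain is joined to the cyclopropane, the methylene C2 is added, and the only ring of the target forms last, when the acyl carbon C1 bonds to C2.
Stereochemistry: the target has no stereocentre, the alkene geometry is fixed by the ring, and the alkene position is set by base equilibration.

Key step: step 4

Remark on the chemistry: the side chain is read as unbranched nonadecyl, so the target is achiral 3-nonadecylcyclohex-2-en-1-one, C25H46O.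

Step 1
Reactants: 1 icosanoic acid
Product: 3 N-methoxy-N-methylicosanamide, via icosanoyl imidazolide 2 (not isolated)
Conditions: CDI (1.2 equiv), THF, 40 °C; then MeNHOMe·HCl (1.5 equiv), rt
Reagents that add atoms: N,O-dimethylhydroxylamine hydrochloride, CNOC.Cl; 1,1'-carbonyldiimidazole, O=C(n1ccnc1)n1ccnc1 (supplies the imidazolyl group of 2 only)
Why: CDI-mediated Weinreb amide formation, in which loss of CO2 drives formation of the acyl imidazolide and the hydroxylamine then displaces imidazole, is a standard activation of long-chain fatty acids.

Step 2
Reactants: 3 N-methoxy-N-methylicosanamide, 4 cyclopropylmagnesium bromide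
Product: 6 1-cyclopropylicosan-1-one, via magnesium hemiaminal chelate 5 (not isolated)
Conditions: c-PrMgBr (1.3 equiv), THF, 0 °C to rt; then 1 M aq. HCl
Reagents that add atoms: cyclopropylmagnesium bromide (4), Br[Mg]C1CC1
Why: In the Weinreb ketone synthesis the five-membered magnesium chelate 5 should persist until the acidic quench, so only one cyclopropyl group is delivered and no tertiary alcohol forms.

Step 3
Reactants: 6 1-cyclopropylicosan-1-one, 7 methyltriphenylphosphonium bromide
Product: 8 (henicos-1-en-2-yl)cyclopropane
Conditions: Ph3PCH3Br (1.5 equiv), KOtBu (1.4 equiv), THF, 0 °C to reflux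
Reagents that add atoms: methyltriphenylphosphonium bromide (7), C[P+](c1ccccc1)(c1ccccc1)c1ccccc1.[Br-]
Why: Wittig methylenation with the unstabilised ylide turns cyclopropyl alkyl ketones into 1-substituted vinylcyclopropanes under basic conditions that never generate a cyclopropylcarbinyl cation, so the three-membered ring stays closed.

Step 4
Reactants: 8 (henicos-1-en-2-yl)cyclopropane, 9 carbon monoxide
Product: 11 3-nonadecylcyclohex-2-en-1-one, via 3-nonadecylcyclohex-3-en-1-one 10 (not isolated)
Conditions: [Rh(CO)2Cl]2 (2.5 mol %), dppp (6 mol %), AgOTf (6 mol %), CO/N2 (1:4, 1 atm), 4 Å MS, DCE, 85 °C; then DBU (0.5 equiv), rt, same flask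
Reagents that add atoms: carbon monoxide (9), [C-]#[O+]
Why: Cationic monovalent rhodium should bind the 1,1-disubstituted alkene of 8 and insert into one of the two equivalent proximal cyclopropane bonds to give a rhodacycle holding C2–C3–C4 as a π-allyl unit and C6 as a σ-alkyl group; CO then inserts into the Rh–C6 bond (forming C6–C1), and reductive elimination from trivalent rhodium joins the acyl carbon C1 to the unsubstituted allyl terminus C2. The closest known reaction type is the rhodium-catalysed [5+1] cycloaddition of 1-substituted vinylcyclopropanes with CO, with the Fe(CO)5-mediated photochemical carbonylation of alkenylcyclopropanes as the older relative. The six-membered ring is closed by this acyl–allyl reductive elimination out of a seven-membered acylrhodacycle, a formal [5+1] ring expansion paid for by the strain of the three-membered ring. Site selectivity between the two allyl termini is needed: bond formation at C2 gives the cyclohexenone, whereas bond formation at C4 would give a strained 2-alkenylcyclobutanone, and the free CH2 terminus is also the less hindered one. Chemoselectivity for CO insertion over β-hydride elimination at C5 is served by the chelating dppp ligand and a low, constant CO pressure, and the substituent on C3 holds alkene and ring in the arrangement that carbon–carbon insertion requires. No stereocentre is formed; the alkene first lies at C3=C4 (10), and DBU moves it through the dienolate formed by deprotonation at C2 into conjugation, the endocyclic trisubstituted enone 11 being the thermodynamic sink.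

**Compound list**
1 | icosanoic acid (arachidic acid) | CCCCCCCCCCCCCCCCCCCC(=O)O | starting material
2 | 1-(1H-imidazol-1-yl)icosan-1-one (icosanoyl imidazolide) | CCCCCCCCCCCCCCCCCCCC(=O)n1ccnc1 | intermediate
3 | N-methoxy-N-methylicosanamide | CCCCCCCCCCCCCCCCCCCC(=O)N(C)OC | intermediate
4 | cyclopropylmagnesium bromide | Br[Mg]C1CC1 | starting material
5 | bromomagnesium 1-cyclopropyl-1-[methoxy(methyl)amino]icosan-1-olate (racemic chelate) | CCCCCCCCCCCCCCCCCCCC(O[Mg]Br)(N(C)OC)C1CC1 | intermediate
6 | 1-cyclopropylicosan-1-one | CCCCCCCCCCCCCCCCCCCC(=O)C1CC1 | intermediate
7 | methyltriphenylphosphonium bromide | C[P+](c1ccccc1)(c1ccccc1)c1ccccc1.[Br-] | starting material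
8 | (henicos-1-en-2-yl)cyclopropane (2-cyclopropylhenicos-1-ene) | CCCCCCCCCCCCCCCCCCCC(=C)C1CC1 | intermediate
9 | carbon monoxide | [C-]#[O+] | starting material
10 | 3-nonadecylcyclohex-3-en-1-one | CCCCCCCCCCCCCCCCCCCC1=CCCC(=O)C1 | intermediate
11 | 3-nonadecylcyclohex-2-en-1-one | CCCCCCCCCCCCCCCCCCCC1=CC(=O)CCC1 | target

Total step count: 4. Longest linear sequence: 4.

**Steps most likely to fail**

Step 4.
- What may go wrong: β-hydride elimination from the rhodacycle may outrun CO insertion and open the vinylcyclopropane to acyclic dienes. A rhodium hydride may move the 1,1-disubstituted alkene along the chain. CO may saturate the metal and stall carbon–carbon insertion.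
- Fallback, from 6 back to 11: it replaces metal insertion into the ring by ionic ring opening followed by a carbonylative closure of an alkyl iodide.
- Me3SiI (CH2Cl2, 0 °C) silylates the ketone oxygen, and iodide attacks a ring CH2. This gives 1-iodo-4-(trimethylsilyloxy)tricos-3-ene F1 (alkene geometry of no consequence).
- Aqueous work-up hydrolyses this compound to 1-iodotricosan-4-one F2.
- Non-basic methylenation with Cp2TiMe2 (toluene, 70 °C) gives 1-iodo-4-methylidenetricosane F3. A basic ylide is avoided because it would re-close the cyclopropane through the enolate.
- Pd(PPh3)4, CO (50 atm), iPr2NEt, benzene, 130 °C (carbonylative Heck-type cyclisation of an alkyl iodide) then takes up CO at the primary carbon.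
- The resulting hex-5-enoyl intermediate carries a substituent on its internal alkene carbon, so it should close 6-endo at the CH2 terminus. This again joins C1 to C2. Base-assisted loss of hydrogen iodide across C2–C3 gives 11.

Step 3.
- What may go wrong: the basic ylide may enolise the ketone, and attack may be slow at a carbonyl flanked by the ring and a waxy chain, so conversion may stall.
- Fallback, from 6 back to 8: a two-stage Peterson olefination.
- Me3SiCH2MgCl with CeCl3 (THF, −78 °C to 0 °C) adds as a small nucleophile of low basicity. It gives 2-cyclopropyl-1-(trimethylsilyl)henicosan-2-ol F4 (racemic).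
- KH in THF then triggers the basic syn-elimination to 8. An acidic elimination is avoided because it would pass through a cyclopropylcarbinyl cation.

Step 2.
- What may go wrong: the waxy amide may precipitate at low temperature and stall the addition. Base-induced cleavage of the N–O bond of the amide may consume substrate.
- Fallback, from 3 back to 6: it changes the oxidation level at which the carbon–carbon bond is made.
- iBu2AlH (THF, −78 °C) reduces 3 to icosanal F5.
- The much more electrophilic aldehyde takes up 4 to give 1-cyclopropylicosan-1-ol F6 (racemic).
- Dess–Martin periodinane (CH2Cl2, rt) oxidises the carbinol to 6 under neutral conditions that leave the ring intact.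

**Further compounds**
F1 | step 4 | 1-iodo-4-(trimethylsilyloxy)tricos-3-ene | CCCCCCCCCCCCCCCCCCCC(O[Si](C)(C)C)=CCCI
F2 | step 4 | 1-iodotricosan-4-one | CCCCCCCCCCCCCCCCCCCC(=O)CCCI
F3 | step 4 | 1-iodo-4-methylidenetricosane | CCCCCCCCCCCCCCCCCCCC(=C)CCCI
F4 | step 3 | 2-cyclopropyl-1-(trimethylsilyl)henicosan-2-ol (racemic) | CCCCCCCCCCCCCCCCCCCC(O)(C[Si](C)(C)C)C1CC1
F5 | step 2 | icosanal | CCCCCCCCCCCCCCCCCCCC=O
F6 | step 2 | 1-cyclopropylicosan-1-ol (racemic) | CCCCCCCCCCCCCCCCCCCC(O)C1CC1
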